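(The earlier runs and the new flask are simulated for an exercise.)

In the green run the left-handed product rose to 23 % by 1.33 min, then only to 29 % by 3.00 min, though 18 % still stood as left-handed substrate. Suspect partner: its 0.54 M is less than the 0.720 M of the two substrates together, which makes it the likely limiting reagent, and the rates should fall as it falls.

common to all: left-handed substrate 0.36 M; right-handed substrate 0.36 M; catalyst 7.2 mM
- green: partner 0.54 M; protic impurity 0.11 M; run made earlier
- alpha: partner 0.540 M; protic impurity 0.0720 M; time 4.0 min
- eta: partner 0.540 M; protic impurity 0.0860 M; time 4.0 min

green run (percent of the left-handed substrate and right-handed substrate together charged)

| time / min | left-handed product / % | left-handed substrate / % |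
|---|---|---|
| 0.250 | 7 | 45 |
| 0.500 | 13 | 32 |
| 1.33 | 23 | 24 |
| 3.00 | 29 | 18 |

(each reading ± 2 percentage points)

- catalyst is single-handed; left-handed substrate and right-handed substrate are mirror images of each other, charged as a racemate, each of them at the stated concentration
- no earlier run changes the charge of protic impurity; that part of a forecast is a guess

- which of the two there is more of at the end, alpha (left-handed product / right-handed product)
- which of the two there is more of at the end, eta (left-handed product / right-handed product)
- amount of left-handed product at the end, in percent of the left-handed substrate and right-handed substrate together charged, alpha
- amount of left-handed product at the end, in percent of the left-handed substrate and right-handed substrate together charged, eta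

So keep partner's books in alpha, in percent of the substrates charged, assuming that protic impurity and each substrate take partner one for one:

partner charged: 75.0 %
protic impurity's entry: 10.0 %
left for the substrates: 65.0 %

That balance is the partner budget, b: partner charged minus protic impurity charged, divided by the two substrates charged together. In eta b is 63.1 %, and in green 59.7 %. On this assumption the books close at any moment:

both products = b + unused protic impurity − unused partner

At its last reading, green held about half of its budget as left-handed product. Keeping that share, although alpha and eta are asked at 4.0 min and that reading stands at 3.00 min, my own reckoning gives:

alpha: 31.6 %
eta: 30.6 %

The forecast expects left-handed product to lead in alpha and left-handed product in eta, and it gives more than my reckoning, 37 % in alpha and 36 % in eta. It names as the likely cause of the stall “partner running out, not loss of selectivity”.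

Alpha gives 34.1 % left-handed and 24.4 % right-handed product; eta gives 33.7 % and 24.0 %. The forecast picked the larger product in both flasks, and its two amounts lie within the tolerance.

    partner + protic impurity → quenched reagent (k = 0.0360 /M/s)
    partner + catalyst + left-handed substrate → catalyst + left-handed product (k = 3.60 /M²/s)
    partner + catalyst + right-handed substrate → catalyst + right-handed product (k = 2.10 /M²/s)

In eta the slowest mode of the flask has a half-life of 10.2 min, longer than the 4.0 min of the run, and 11 % of the partner charge is still there. In alpha the books read 65.0 % plus 2.03 % of unused protic impurity minus 8.52 % of unused partner, which makes 58.5 % against 58.5 % of products.

Take a neighbour of eta charged with 0.21 M of protic impurity: its b is 45.8 %, and the books add 8.37 % and subtract 4.13 %, giving 50.1 %. The computed flask holds 29.7 % left-handed and 20.4 % right-handed product at 4.00 min.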